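Substrate at 0.10 M and partner at 0.150 M are charged alike in teal, red, Saturday's and Tuesday's, so free catalyst and time are what differ.

| setting | teal | red | Saturday's | Tuesday's |
|---|---|---|---|---|
| substrate | 0.10 M | 0.10 M | 0.10 M | 0.10 M |
| partner | 0.15 M | 0.15 M | 0.150 M | 0.150 M |
| free catalyst | 2.3 mM | 5.2 mM | 8.4 mM | 2.8 mM |
| remark | run made earlier | run made earlier |  |  |
| time |  |  | 12 min | 12 min |

| run | time / min | product / % | catalyst intermediate D / % | substrate / % | catalyst intermediate A / % |
|---|---|---|---|---|---|
| teal | 0.667 | 0 | 0 | 95 | 1 |
| teal | 1.50 | 2 | 2 | 98 | 1 |
| teal | 4.00 | 6 | 0 | 92 | 0 |
| teal | 8.00 | 11 | 1 | 88 | 0 |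
| red | 1.00 | 2 | 2 | 94 | 0 |
| red | 3.00 | 8 | 0 | 87 | 0 |
| red | 5.00 | 16 | 3 | 80 | 0 |
| red | 8.00 | 23 | 1 | 71 | 1 |

(each reading ± 1.5 percentage points)

- steps that have been proposed: substrate + free catalyst -> catalyst intermediate A; partner + catalyst intermediate A -> catalyst intermediate B; catalyst intermediate B -> by-product + catalyst intermediate C; catalyst intermediate C -> catalyst intermediate D; catalyst intermediate D -> free catalyst + product; catalyst intermediate C -> spent catalyst

- which of these there is most of at the end, counted by the substrate in it, Saturday's (product / substrate / catalyst intermediate D / catalyst intermediate A)
- which of these there is most of at the end, counted by the substrate in it, Tuesday's (product / substrate / catalyst intermediate D / catalyst intermediate A)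
- how much there is at the end of the one of these that leads, in percent of the substrate charged: Saturday's
- how much there is at the end of the one of these that leads, in percent of the substrate charged: Tuesday's

Partner is charged in excess of substrate, but the proposed steps consume it along with substrate and share the catalyst charged among several forms, so neither partner nor free catalyst stays constant. This reckoning therefore rests on an assumption: the rate per unit of catalyst charged stays as red showed it. On that assumption substrate falls by a fixed fraction per catalyst-minute, a pseudo-first-order picture. Scaled on red's last reading, 71% substrate at 8.00 min, each flask's charge and time fold into one number: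

dose number = ln(substrate charged / substrate left in red) × (catalyst × time of the flask) / (catalyst × time of red)

Saturday's: 0.830; Tuesday's: 0.277

This dose number counts how many times the catalyst-minutes of a flask shrink its substrate by the factor e:

substrate left = substrate charged / exp(dose number)

Saturday's: 43.6%; Tuesday's: 75.8%

The test is teal, which had no part in the scale. Its last reading reckons to 85.9% and reads 88%, a gap of 2.1 percentage points beside a scatter of 1.5 points. But Saturday's reckoned substrate lies below anything red reached.

Each catalyst holds one substrate at most, which on Saturday's is 8.40% of the substrate charged. By this reckoning product there falls between 48.0% and 56.4%, above substrate. This reckoning takes product at about 52.2% on Saturday's and substrate leading at 75.8% on Tuesday's.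

The forecast differs slightly, with product at 49% on Saturday's, “this is a close call”, and substrate at 78% on Tuesday's.

The flasks give product at 55.4% on Saturday's and substrate at 77.4% on Tuesday's.

    substrate + free catalyst → catalyst intermediate A (k = 34.0 L mol⁻¹ min⁻¹)
    partner + catalyst intermediate A → catalyst intermediate B (k = 26.0 L mol⁻¹ min⁻¹)
    catalyst intermediate B → by-product + catalyst intermediate C (k = 3.40 min⁻¹)
    catalyst intermediate C → catalyst intermediate D (k = 3.70 min⁻¹)
    catalyst intermediate D → free catalyst + product (k = 2.70 min⁻¹)
    catalyst intermediate C → spent catalyst (k = 0.00960 min⁻¹)

At the end of Saturday's, substrate and product leave 5.50% of the substrate charged in the catalyst's other forms, with free catalyst at 34.6% of the catalyst charged. The dose number 0.830 gave 43.6% substrate against 39.1% there, and 0.277 gave 75.8% against 77.4% on Tuesday's. A neighbour of Saturday's with partner at 0.060 M has the same catalyst and time, so the same dose number and the same reckoned 43.6%, yet its substrate stands at 54.0%.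

The runs stem from a simulated flask for substances that don't exist.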